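From the earliest readings of the elm run I added two columns together, left-handed product and left-handed substrate, and that sum was what I watched.

| flask | left-handed substrate | right-handed substrate | reagent | free catalyst | racemization catalyst | temperature | remark | time |
|---|---|---|---|---|---|---|---|---|
| elm | 0.020 M | 0.020 M | 0.060 M | 92 µM | 28 µM | 25 °C | the very flask that is asked about, followed so far |  |
| cedar | 0.020 M | 0.020 M | 0.060 M | 92 µM | 28 µM | 10 °C | run made earlier |  |
| flask | 0.020 M | 0.020 M | 0.0600 M | 92 µM | 28 µM | 25 °C |  | 4.0 d |

- elm (time / h: left-handed product / %, left-handed substrate / %): 8.00: 25.3, 28.0; 20.0: 41.5, 12.4; 40.0: 50.4, 3.6; 96.0: 54.6, 0.3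
- cedar (time / h: left-handed product / %, left-handed substrate / %): 15.0: 20.2, 35.8; 40.0: 39.6, 22.6; 96.0: 57.4, 7.4; 192: 62.5, 1.2

(each reading ± 0.5 percentage points)

- dusk: at 4.0 d raise the temperature by 15 K, then wait 4.0 d
- spring: at 4.0 d take out 90% of the left-handed product then present, then wait 4.0 d
- midnight: at 4.0 d add reagent, 50.0% of the amount charged, then wait 4.0 d
- winter: at 4.0 d add free catalyst, 100% of the amount charged, then wait 4.0 d
- summer: change nothing and wait 4.0 d more

- free catalyst is single-handed; left-handed substrate and right-handed substrate are mirror images of each other, charged as a racemate, each of them at the stated concentration
- what is taken out of left-handed product is counted as made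
- "the catalyst" is free catalyst with its forms; racemization catalyst is a second catalyst
- additions bring no volume worth counting

- left-handed product, in percent of the left-handed substrate and right-handed substrate together first charged, at 4.0 d
- which option adds most left-handed product ("none" when 2 percentage points or less is all one gets) (dusk / spring / midnight / winter / summer / none)
- left-handed product present, with what was taken out counted in, in percent of the left-handed substrate and right-handed substrate together first charged, after winter
- left-handed product present, with what was taken out counted in, in percent of the left-handed substrate and right-handed substrate together first charged, after summer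

I pictured two extreme flasks. In one the racemization catalyst does nothing, and left-handed product ends at half the substrate charged. In the other it outlasts the run, and right-handed substrate keeps feeding across, towards the full charge.

The elm flask lay between them, and the sum showed where. It ran from 53.3% at 8.00 h to 54.9% at 96.0 h and averaged 54.0%. I called this the ceiling: left-handed product plus the left-handed substrate still able to become it, once crossing has stopped. So, within the scatter of the readings, crossing in the elm run had stopped by about the first reading, though the right-handed side, some 46.0% of the charge, still outweighed the left-handed substrate read there. The cedar run, with the same charges at 10 °C, reached 63.7%, more than the elm run, so the ceiling has to be read run by run.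

Below the ceiling I treated the fall as pseudo-first-order in [left-handed substrate], with [reagent] and [free catalyst] taken as steady. Elm gave 0.0641 h⁻¹, which carried the 40.0 h reading forward to a remainder of 0.0994% at 4.0 d. I therefore committed to 53.9% at that time, a little under the 54.6% read there, and to the ceiling after winter and after summer. No option brings racemization catalyst, so each had just that remainder to finish, less than the 2 percentage points that counts, and I said none.

The forecast gave 54.4%, 54.7% after winter, 54.6% after summer and none as best, on the grounds of “time-dependent death of the racemization catalyst”. The flask gave 53.9%, 54.0% after winter, 54.0% after summer and none as best, each option adding 0.13 points.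

    left-handed substrate + racemization catalyst ⇌ right-handed substrate + racemization catalyst, rate k1*[racemization catalyst]*[left-handed substrate] forward; the back reaction follows from the equilibrium constant (k = 320 L mol⁻¹ min⁻¹, Ea = 52.0 kJ mol⁻¹)
    reagent + free catalyst + left-handed substrate → free catalyst + left-handed product (k = 280 L² mol⁻² min⁻¹, Ea = 47.0 kJ mol⁻¹)
    racemization catalyst → spent catalyst (k = 0.00970 min⁻¹, Ea = 94.0 kJ mol⁻¹)
    reagent + free catalyst + right-handed substrate → free catalyst + right-handed product (k = 3.70 L² mol⁻² min⁻¹, Ea = 48.0 kJ mol⁻¹)
    (constants at 25 °C)

The ceiling as read from the elm run, 54.0%, stood 0.10 points above the flask's 53.9%, and the flask held 0.132% of left-handed substrate at 96.0 h. The ceiling stood so low because of the path from racemization catalyst to spent catalyst: by that path alone the racemization catalyst had a half-life of 1.2 h, and the same flask without the path gave 89.7% at 4.0 d, not 53.9%. The neighbour flask with 3.7 × 10⁻⁴ M of free catalyst held 0% left-handed substrate at 96.0 h, so its 61.0% of left-handed product was its ceiling, 7 points above the one read from the elm run.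

The readings were computed on assumed constants; noise was put on by code.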